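Assumption: atoms carry germacrane numbers (C1/C5 ether bridge, C4/C15 spiro-epoxide, C6–O–C12 lactone, C8 ester, C14 aldehyde carbon); D-glucal and 3-methylfuran-2(5H)-one are taken as commercial. The route is a paper proposal; nothing here has been run.

**Retrosynthetic overview**
1. Target 22 ⇐ exo-face epoxidation of C4=C15 and methacryloylation of the C8 alcohol 20.
2. Eight-membered ring (C8–C9 bond, C8 stereocentre) ⇐ electrochemical Cr/Ni-catalysed Nozaki–Hiyama–Kishi ring closure of bromoenal–aldehyde 19.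
3. trans-6,12-Lactone (C6–C7 bond) ⇐ Barbier allylation of tetrahydropyran aldehyde 12 with α-(bromomethyl)butenolide 14, then translactonisation.
4. cis-2,6-Tetrahydropyran ⇐ Achmatowicz rearrangement/Kishi reduction of furyl carbinol 4, whose carbinol centre (C5) comes from D-glucal.
5. Ring order: furan → tetrahydropyran → γ-lactone → carbocycle (oxocene bridge) → spiro-epoxide.

**Route**

Step 1
Reactants: 1 D-glucal
Product: 2 (R)-1-(furan-2-yl)ethane-1,2-diol
Conditions: InCl3·3H2O (10 mol %), MeCN, rt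
Reagents that add atoms: none
Why: Lewis-acid-promoted Ferrier-type ionisation, ring contraction and dehydration of the glycal to the furan; sugar C5 is untouched and becomes the (R)-carbinol (future C5).

Step 2
Reactants: 2 (R)-1-(furan-2-yl)ethane-1,2-diol
Product: 3 (R)-1-(furan-2-yl)-2-(triisopropylsilyloxy)ethanol
Conditions: TIPSCl (1.05 equiv), imidazole, DMF, 0 °C
Reagents that add atoms: chlorotriisopropylsilane, CC(C)[Si](Cl)(C(C)C)C(C)C
Why: Steric differentiation gives selective silylation of the primary hydroxyl; TIPS resists the later TFA step and O→O migration.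

Step 3
Reactants: 3 (R)-1-(furan-2-yl)-2-(triisopropylsilyloxy)ethanol
Product: 4 (R)-1-[5-(2-hydroxyethyl)furan-2-yl]-2-(triisopropylsilyloxy)ethanol
Conditions: n-BuLi (2.2 equiv), THF, −78 → 0 °C; oxirane, 0 °C → rt; H2O
Reagents that add atoms: oxirane, C1CO1
Why: Alkoxide formation and α-lithiation of the furan at C5 (dianion), then epoxide opening by the furyllithium; the stereocentre is not involved.

Step 4
Reactants: 4 (R)-1-[5-(2-hydroxyethyl)furan-2-yl]-2-(triisopropylsilyloxy)ethanol
Product: 6 (2R,6S)-6-(2-hydroxyethyl)-2-(triisopropylsilyloxymethyl)-2H-pyran-3(6H)-one (2,6-cis), via pyranone hemiketal 5 (not isolated)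
Conditions: NBS, NaHCO3, NaOAc, THF/H2O, 0 °C; then Et3SiH, TFA, CH2Cl2, −40 → 0 °C
Reagents that add atoms: water, O
Why: Achmatowicz oxidative ring expansion followed by Kishi reduction; hydride adds to the cyclic oxocarbenium ion anti to the C5 substituent, so C1 is set 2,6-cis by the glucal-derived centre.

Step 5
Reactants: 6 (2R,6S)-6-(2-hydroxyethyl)-2-(triisopropylsilyloxymethyl)-2H-pyran-3(6H)-one
Product: 7 (2R,6R)-6-(2-hydroxyethyl)-2-(triisopropylsilyloxymethyl)oxan-3-one (2,6-cis)
Conditions: H2 (1 atm), 10 % Pd/C, EtOAc, rt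
Reagents that add atoms: none
Why: Heterogeneous hydrogenation of the conjugated, cis-disubstituted enone C=C; no stereocentre is created.

Step 6
Reactants: 7 (2R,6R)-6-(2-hydroxyethyl)-2-(triisopropylsilyloxymethyl)oxan-3-one
Product: 8 2-[(2R,6S)-5-methylidene-6-(triisopropylsilyloxymethyl)oxan-2-yl]ethanol (2,6-cis)
Conditions: Ph3PCH3Br (3 equiv), KOt-Bu (2.9 equiv), THF, 0 °C → rt
Reagents that add atoms: methyltriphenylphosphonium bromide, C[P+](c1ccccc1)(c1ccccc1)c1ccccc1.[Br-]
Why: Wittig methylenation of the ketone with excess ylide (one equivalent is consumed by the free hydroxyl); the 2,6-cis ring is also the thermodynamic one if C5 enolises transiently.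

Step 7
Reactants: 8 2-[(2R,6S)-5-methylidene-6-(triisopropylsilyloxymethyl)oxan-2-yl]ethanol
Product: 9 2-[(2R,6S)-5-methylidene-6-(triisopropylsilyloxymethyl)oxan-2-yl]acetaldehyde
Conditions: Dess–Martin periodinane, NaHCO3, CH2Cl2, 0 °C → rt
Reagents that add atoms: none
Why: Buffered Dess–Martin oxidation of the primary alcohol to the aldehyde without touching the silyl ether or the exocyclic alkene.

Step 8
Reactants: 9 2-[(2R,6S)-5-methylidene-6-(triisopropylsilyloxymethyl)oxan-2-yl]acetaldehyde
Product: 10 (E)-3-(dimethylamino)-2-[(2R,6S)-5-methylidene-6-(triisopropylsilyloxymethyl)oxan-2-yl]prop-2-enal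
Conditions: t-BuOCH(NMe2)2 (1.5 equiv), toluene, 60 °C
Reagents that add atoms: tert-butoxybis(dimethylamino)methane (Bredereck's reagent), CN(C)C(OC(C)(C)C)N(C)C
Why: Aminomethylenation of the aldehyde α-CH2 gives a vinylogous formamide that installs C9 and masks C14 as a non-electrophilic carbonyl; any retro-oxa-Michael opening re-closes to the favoured 2,6-cis ring.

Step 9
Reactants: 10 (E)-3-(dimethylamino)-2-[(2R,6S)-5-methylidene-6-(triisopropylsilyloxymethyl)oxan-2-yl]prop-2-enal
Product: 11 (E)-3-(dimethylamino)-2-[(2R,6S)-6-(hydroxymethyl)-5-methylideneoxan-2-yl]prop-2-enal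
Conditions: TBAF (1.2 equiv), THF, 0 °C → rt
Reagents that add atoms: none
Why: Fluoride-mediated cleavage of the silyl ether; the vinylogous amide is inert.

Step 10
Reactants: 11 (E)-3-(dimethylamino)-2-[(2R,6S)-6-(hydroxymethyl)-5-methylideneoxan-2-yl]prop-2-enal
Product: 12 (2S,6R)-6-[(E)-1-(dimethylamino)-3-oxoprop-1-en-2-yl]-3-methylideneoxane-2-carbaldehyde
Conditions: Dess–Martin periodinane, NaHCO3, CH2Cl2, 0 °C; used at once
Reagents that add atoms: none
Why: Neutral Dess–Martin oxidation gives the C6 aldehyde without base, which would isomerise this β,γ-unsaturated α-alkoxy aldehyde or epimerise C5.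

Step 11
Reactants: 13 3-methylfuran-2(5H)-one
Product: 14 3-(bromomethyl)furan-2(5H)-one
Conditions: NBS (1.05 equiv), AIBN (cat.), PhCF3, reflux
Reagents that add atoms: N-bromosuccinimide, BrN1C(=O)CCC1=O
Why: Wohl–Ziegler radical bromination of the allylic methyl group, the known entry to this 2-(alkoxycarbonyl)allyl bromide.

Step 12
Reactants: 12 (2S,6R)-6-[(E)-1-(dimethylamino)-3-oxoprop-1-en-2-yl]-3-methylideneoxane-2-carbaldehyde; 14 3-(bromomethyl)furan-2(5H)-one
Product: 16 trans-6,12-lactone alcohol [α-methylene-γ-butyrolactone on C6/C7 with CH2OH (C8) on C7; C1/C5/C6/C7 as in 22], via Barbier adduct 15 (not isolated)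
Conditions: In powder (1.5 equiv), THF/H2O (1:1), rt; then DBU (0.3 equiv), CH2Cl2, rt
Reagents that add atoms: none
Why: Indium Barbier 2-(alkoxycarbonyl)allylation through a Zimmerman–Traxler chair (ring-locked E-type allylindium gives C6/C7 anti) with Cram-chelate attack via the ring oxygen setting C6 syn to O5; base-mediated translactonisation then gives the more substituted trans-β,γ-disubstituted lactone and frees C8–OH.

Step 13
Reactants: 16 trans-6,12-lactone alcohol
Product: 17 trans-6,12-lactone C8 aldehyde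
Conditions: Dess–Martin periodinane, NaHCO3, CH2Cl2, 0 °C; filtered and used at once
Reagents that add atoms: none
Why: Buffered Dess–Martin oxidation under non-basic conditions, because the aldehyde is epimerisable at C7 and is a β-acyloxy aldehyde.

Step 14
Reactants: 17 trans-6,12-lactone C8 aldehyde
Product: 19 (E)-bromoenal aldehyde [C9H(Br)=C10(CHO) on C1; Br trans to CHO], via bromovinyl iminium bromide 18 (not isolated)
Conditions: (COBr)2 (1.2 equiv), CH2Cl2, −78 → −20 °C; then pH 7 phosphate buffer, 0 °C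
Reagents that add atoms: oxalyl bromide, BrC(=O)C(=O)Br; water, O
Why: Vilsmeier-type activation of the vinylogous formamide oxygen, bromide addition–elimination and iminium hydrolysis give the β-bromo enal; Br trans to CHO is the thermodynamic geometry, as in 2-alkyl-2-enals.

Step 15
Reactants: 19 (E)-bromoenal aldehyde
Product: 20 (1R,5S,6S,7R,8R,9E)-8-hydroxy-14-oxo-1,5-epoxygermacra-4(15),9,11(13)-trien-6,12-olide
Conditions: CrCl3 (20 mol %), NiBr2·glyme/neocuproine (2 mol %), Cp2ZrCl2 (1.2 equiv), Bu4NBr, DMF (2 mM), Al(+)|Ni foam(−), undivided cell, constant current, rt; aqueous work-up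
Reagents that add atoms: none
Why: Proposed new method: an electrochemically driven, Cr/Ni-catalytic Nozaki–Hiyama–Kishi ring closure of a β-bromo-α-formyl alkene (a vinylogous acyl bromide) onto an aliphatic aldehyde across a cis-2,6-tetrahydropyran; cathodically formed Ni(0) inserts into the activated C(sp2)–Br bond with retention and transmetalates to Cr(III), the alkenyl–Cr (cis to C1, so only the C8 aldehyde is in reach) adds through a Felkin–Anh arrangement (C7–C11 anti to incoming C9, tether through C6) to give the 8R alkoxide, Cp2ZrCl2 frees Cr for cathodic turnover, and current-limited generation of the organochromium acts as built-in high dilution; closest known chemistry is the intermolecular electrochemical catalytic NHK alkenylation of aldehydes and stoichiometric CrCl2/NiCl2 closures of oxa-bridged medium rings.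

Step 16
Reactants: 20 (1R,5S,6S,7R,8R,9E)-8-hydroxy-14-oxo-1,5-epoxygermacra-4(15),9,11(13)-trien-6,12-olide
Product: 21 (1R,5S,6S,7R,8R,9E)-8-(methacryloyloxy)-14-oxo-1,5-epoxygermacra-4(15),9,11(13)-trien-6,12-olide
Conditions: methacrylic anhydride (2 equiv), Et3N, DMAP (0.2 equiv), CH2Cl2, 0 °C
Reagents that add atoms: methacrylic anhydride, CC(=C)C(=O)OC(=O)C(C)=C
Why: DMAP-catalysed acylation of the secondary allylic alcohol at low temperature, too mild for translactonisation to O8 or elimination.

Step 17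
Reactants: 21 (1R,5S,6S,7R,8R,9E)-8-(methacryloyloxy)-14-oxo-1,5-epoxygermacra-4(15),9,11(13)-trien-6,12-olide
Product: 22 (1R,4R,5R,6S,7R,8R,9E)-8-(methacryloyloxy)-14-oxo-1,5:4,15-diepoxygermacra-9,11(13)-dien-6,12-olide (CNP0257628.1)
Conditions: dimethyldioxirane (1.2 equiv, acetone), CH2Cl2, −20 → 0 °C
Reagents that add atoms: dimethyldioxirane, CC1(C)OO1
Why: Electrophilic epoxidation of the only electron-rich alkene (the enal, methacrylate and α-methylene lactone C=C are deactivated) on the exo face, anti to the C5–C6 bond and the eight-membered bridge, which sets C4 as R.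

**Compound list**
1 | D-glucal (1,5-anhydro-2-deoxy-D-arabino-hex-1-enitol) | OC[C@H]1OC=C[C@@H](O)[C@@H]1O | starting material
2 | (R)-1-(furan-2-yl)ethane-1,2-diol | OC[C@@H](O)c1ccco1 | intermediate
3 | (R)-1-(furan-2-yl)-2-(triisopropylsilyloxy)ethanol | CC(C)[Si](C(C)C)(C(C)C)OC[C@@H](O)c1ccco1 | intermediate
4 | (R)-1-[5-(2-hydroxyethyl)furan-2-yl]-2-(triisopropylsilyloxy)ethanol | CC(C)[Si](C(C)C)(C(C)C)OC[C@@H](O)c1ccc(CCO)o1 | intermediate
5 | (2R)-6-hydroxy-6-(2-hydroxyethyl)-2-(triisopropylsilyloxymethyl)-2H-pyran-3(6H)-one (hemiketal, anomer mixture) | CC(C)[Si](C(C)C)(C(C)C)OC[C@H]1OC(O)(CCO)C=CC1=O | intermediate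
6 | (2R,6S)-6-(2-hydroxyethyl)-2-(triisopropylsilyloxymethyl)-2H-pyran-3(6H)-one (2,6-cis) | OCC[C@H]1C=CC(=O)[C@H](O1)CO[Si](C(C)C)(C(C)C)C(C)C | intermediate
7 | (2R,6R)-6-(2-hydroxyethyl)-2-(triisopropylsilyloxymethyl)oxan-3-one (2,6-cis) | OCC[C@H]1CCC(=O)[C@H](O1)CO[Si](C(C)C)(C(C)C)C(C)C | intermediate
8 | 2-[(2R,6S)-5-methylidene-6-(triisopropylsilyloxymethyl)oxan-2-yl]ethanol | OCC[C@H]1CCC(=C)[C@H](O1)CO[Si](C(C)C)(C(C)C)C(C)C | intermediate
9 | 2-[(2R,6S)-5-methylidene-6-(triisopropylsilyloxymethyl)oxan-2-yl]acetaldehyde | O=CC[C@H]1CCC(=C)[C@H](O1)CO[Si](C(C)C)(C(C)C)C(C)C | intermediate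
10 | (E)-3-(dimethylamino)-2-[(2R,6S)-5-methylidene-6-(triisopropylsilyloxymethyl)oxan-2-yl]prop-2-enal | CN(C)/C=C(/C=O)[C@H]1CCC(=C)[C@H](O1)CO[Si](C(C)C)(C(C)C)C(C)C | intermediate
11 | (E)-3-(dimethylamino)-2-[(2R,6S)-6-(hydroxymethyl)-5-methylideneoxan-2-yl]prop-2-enal | CN(C)/C=C(/C=O)[C@H]1CCC(=C)[C@H](O1)CO | intermediate
12 | (2S,6R)-6-[(E)-1-(dimethylamino)-3-oxoprop-1-en-2-yl]-3-methylideneoxane-2-carbaldehyde | CN(C)/C=C(/C=O)[C@H]1CCC(=C)[C@H](O1)C=O | intermediate
13 | 3-methylfuran-2(5H)-one | CC1=CCOC1=O | starting material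
14 | 3-(bromomethyl)furan-2(5H)-one | BrCC1=CCOC1=O | intermediate
15 | Barbier adduct: 3-methylidene-γ-butyrolactone carrying at its β-carbon (C7) the C6 carbinol attached to the tetrahydropyran (O5/O6 syn, C6/C7 anti) | CN(C)/C=C(/C=O)[C@H]1CCC(=C)[C@H](O1)[C@@H](O)[C@H]2COC(=O)C2=C | intermediate
16 | trans-6,12-lactone alcohol: α-methylene-γ-butyrolactone with the tetrahydropyran on C6 and CH2OH (C8) on C7, trans | CN(C)/C=C(/C=O)[C@H]1CCC(=C)[C@H](O1)[C@H]2OC(=O)C(=C)[C@@H]2CO | intermediate
17 | trans-6,12-lactone C8 aldehyde (CHO on C7) | CN(C)/C=C(/C=O)[C@H]1CCC(=C)[C@H](O1)[C@H]2OC(=O)C(=C)[C@@H]2C=O | intermediate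
18 | bromovinyl iminium bromide [C9H(Br)=C10–CH=NMe2+ Br−; rest as 17] | C[N+](C)=C/C(=C/Br)[C@H]1CCC(=C)[C@H](O1)[C@H]2OC(=O)C(=C)[C@@H]2C=O.[Br-] | intermediate
19 | (E)-bromoenal aldehyde [C9H(Br)=C10(CHO) on C1, Br trans to CHO; lactone aldehyde as 17] | Br/C=C(/C=O)[C@H]1CCC(=C)[C@H](O1)[C@H]2OC(=O)C(=C)[C@@H]2C=O | intermediate
20 | (1R,5S,6S,7R,8R,9E)-8-hydroxy-14-oxo-1,5-epoxygermacra-4(15),9,11(13)-trien-6,12-olide | O[C@@H]1/C=C(/C=O)[C@H]2CCC(=C)[C@H](O2)[C@H]2OC(=O)C(=C)[C@@H]21 | intermediate
21 | (1R,5S,6S,7R,8R,9E)-8-(methacryloyloxy)-14-oxo-1,5-epoxygermacra-4(15),9,11(13)-trien-6,12-olide | C=C(C)C(=O)O[C@@H]1/C=C(/C=O)[C@H]2CCC(=C)[C@H](O2)[C@H]2OC(=O)C(=C)[C@@H]21 | intermediate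
22 | (1R,4R,5R,6S,7R,8R,9E)-8-(methacryloyloxy)-14-oxo-1,5:4,15-diepoxygermacra-9,11(13)-dien-6,12-olide (CNP0257628.1) | C=C(C)C(=O)O[C@@H]1/C=C(/C=O)[C@H]2CC[C@@]3(CO3)[C@H](O2)[C@H]2OC(=O)C(=C)[C@@H]21 | target

**Step count and risks**
Total steps: 17. Longest linear sequence: 16 (steps 1–10 and 12–17; step 11 is a one-step branch).

Most likely to fail:

- **Step 15 (the proposed electrochemical ring closure).** Failure modes are no cyclisation, oligomerisation through the enal carbonyl, or the wrong C8 epimer. Fallback, setting out from 19 and returning at 20: exchange the vinylogous acyl bromide with NaI in acetone to the iodoenal F1, then cyclise by the classical thermal, stoichiometric Nozaki–Hiyama–Kishi protocol (CrCl2 in large excess, NiCl2 1 mol %, DMSO/THF, syringe-pump addition, rt), the established way to close oxa-bridged medium rings.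

- **Step 12 (Barbier allylation and translactonisation).** The aldehyde 12 is isomerisation-prone, and C6 depends on chelation through the ring oxygen under aqueous indium conditions, which may be only moderate. Fallback, setting out from 12 and 14 and returning at 16: abandon the in-situ aqueous Barbier process. Pre-form the allylzinc bromide F2 from 14 (activated Zn, THF, 0 °C) and add it at −78 °C to the pre-formed MgBr2·OEt2 chelate of 12 in CH2Cl2 (Reformatsky-type addition under enforced Cram-chelate control) to give 15. Then translactonise under acid (CSA, CH2Cl2) instead of base to reach 16.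

- **Step 17 (late epoxidation).** The risk is the wrong face at C4 or over-oxidation of the enal. Fallback, setting out from 21 and returning at 22: a two-step halohydrin route. NBS in THF/H2O gives the bromohydrin F3 by anti addition (water opens the bromonium ion at the tertiary C4), and Ag2O in CH2Cl2 closes the epoxide. Oxygen ends on the face opposite to the one the electrophile attacks, so this is stereocomplementary to direct dioxirane epoxidation and is the remedy if DMDO gives the C4 epimer.

Further compounds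
F1 | step 15 | (E)-iodoenal aldehyde [iodo analogue of 19] | I/C=C(/C=O)[C@H]1CCC(=C)[C@H](O1)[C@H]2OC(=O)C(=C)[C@@H]2C=O
F2 | step 12 | [(2-oxo-2,5-dihydrofuran-3-yl)methyl]zinc bromide | Br[Zn]CC1=CCOC1=O
F3 | step 17 | C4 bromohydrin of 21 [4-hydroxy-15-bromo, OH on the face of the target epoxide oxygen] | C=C(C)C(=O)O[C@@H]1/C=C(/C=O)[C@H]2CC[C@@](O)(CBr)[C@H](O2)[C@H]2OC(=O)C(=C)[C@@H]21
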